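The ratio c(target)/c(substrate) at which a flask stops gaining target was the single item of a short meeting on these four flasks.

    free enzyme → unfolded enzyme (k1 = 3.0 × 10⁻⁵ /min, Ea1 = 226 kJ/mol)
    substrate + free enzyme ⇌ complex (K2 = 220 /M, k2 = 1.1 × 10⁵ /M/s, Ea2 = 14.0 kJ/mol, ΔH2 = −29.0 kJ/mol)
    complex ⇌ free enzyme + target (K3 = 0.033 M, k3 = 1100 /min, Ea3 = 78.0 kJ/mol, ΔH3 = −57.0 kJ/mol)
    (constants at 40 °C)

| flask | substrate | free enzyme | temperature | time | remark |
|---|---|---|---|---|---|
| grey | 0.016 M | 0.0045 mol% | 20 °C | 10 h |  |
| red | 0.016 M | 0.0045 mol% |  | 10 h | at 20 °C until 8.0 h, from then on at 60 °C |
| green | 0.016 M | 0.0045 mol% | 60 °C | 10 h |  |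
| amber | 0.016 M | 0.0045 mol% | 40 °C | 10 h |  |

* the best flask by amount of target, in percent of the substrate charged; "all alike" if 1.5 percentage points covers them all (grey / red / green / amber / all alike)
* amount of target at the end, in percent of the substrate charged, grey
* amount of target at the end, in percent of the substrate charged, red
* amount of target at the end, in percent of the substrate charged, green
* amount of target at the end, in percent of the substrate charged, amber

- at 40 °C the constants are as listed, elsewhere as the activation energies and enthalpies make them

I proposed to carry the product of the binding and release constants at the flask's temperature, which is 0.999 at 60 °C, under the name rest ratio: the value of c(target)/c(substrate) once both steps stand at equilibrium. I pointed out that the enzyme cancels from this product, so it contains no concentration. The share of target is then the rest ratio divided by one plus the rest ratio, as the enzyme, charged at 0.0045 mol% of the substrate, is far less than the substrate.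

The two enthalpies sum to −86.0 kJ/mol, so I put the rest ratio at 69.1 for grey and 7.26 for amber. The shares came to 98.6 % for grey, 87.9 % for amber and 50.0 % for green, and I named grey as best, its rest ratio being the highest.

A colleague objected that these are end points and asked whether the cold enzyme gets there. I answered with the pass time, the charge of substrate divided by the release rate constant times the enzyme charged, which is the time for one pass if the enzyme stood as complex throughout. At 20 °C it is 2.60 h, shorter than the 8.0 h red spends cold. I conceded that this is a floor.

Another member asked whether green loses its enzyme first. I replied that the pass time at 60 °C is 3.34 min, far shorter than the 3.03 h lifetime of free enzyme there, so green reaches its rest ratio while enzyme is still active. Red has 2.00 h after the change, again longer than that pass time, so I committed to red falling to green's share. It was minuted that I expected thermodynamic, not kinetic, control in these flasks, the pass time at 20 °C being shorter than the 10 h allowed.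

The forecast names grey as best, with 98.6 % for grey, 50 % for red, 50 % for green and 87.9 % for amber, and says of red that “its still-active enzyme quickly brings it back”.

The simulation gives 98.6 % for grey, 50.0 % for red, 50.0 % for green and 87.9 % for amber, so grey is best. Red lost target after the change: it held 98.6 % target at 8.00 h and 50.0 % at 10.0 h, when 29.4 % of its catalyst was unfolded. In the neighbouring flask, red is charged with 0.027 M of substrate at the same loading. The rest ratio at 60 °C holds no concentration and stays 0.999, and the reckoned share stays 50.0 %. That neighbour ends with 50.0 % target and 50.0 % substrate.

The constants used here were chosen freely; no experiment stands behind them.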